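## The problem

The target 33 joins four rings: a 2,4-diformylphloroglucinol ring A, a dihydropyran ring B, a nine-membered carbocycle C and a gem-dimethylcyclobutane ring D. Ring C is numbered C1–C9 (C1 and C9 shared with ring D, whose other carbons are C10 and C11; C4 the oxygen-bearing quaternary carbon; C5 the ring-B methine; C8 the methylidene carbon), and the phenyl-bearing carbon of ring B is C1'. There are five stereocentres, C1' (S), C5 (R), C4 (S), C1 (S) and C9 (R): on ring B the phenyl group is trans to C6 and the C4 methyl group is cis to C6, so rings B and C are trans-fused, and ring D is trans-fused as well. C1' can steer C5 (reaction of a ring-B enolate next to it) and C5 can steer C4 (addition to a C4 carbonyl group), but C1 and C9 lie two methylene groups beyond C4 and cannot be set by relay, so two enantiopure halves must be joined. C9 can be corrected by epimerisation only while a carbonyl group sits on it, and C4, once it is a tertiary aryl ether, must never be ionised. The phenol-flanked aldehydes do not survive carbanions, organometallics or dissolving metals, and the 1,1-disubstituted alkene does not survive strong acid, halonium sources or hydrogenation. The nine-membered ring is the costly element: its closure pays transannular strain and must be irreversible and run at high dilution. The key step is possible because C7, C8 and the exocyclic CH2 form a 2-substituted allyl unit with interchangeable termini, while C6 is a methylene group that can carry a removable anion-stabilising group. A C6 carbanion attacking either allyl terminus gives the same C6–C7 bond and the same alkene.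

## Retrosynthesis

**Formyl groups (33 ⇒ 32 ⇒ 31).** The two aryl–CHO bonds are cut first. The aldehydes would not survive any earlier step, and in diol 32 the only two free positions of ring A are the ones to be formylated, so regiochemistry needs no control. Bis(methoxymethyl) ether 31 is the protected form. The forward formylation must spare the methylidene group.

**Ring C at C6–C7 (31 ⇒ 30 ⇒ 29).** Neighbouring cuts are less attractive. C7–C8 needs an sp2–sp3 coupling and a vinyl group on C5; C3–C4 would close the ring at a quaternary centre; C8–C9 would put the closing bond on the epimerisable cyclobutane carbon. C6 is the one ring-C carbon where a sulfone can be parked beside an existing stereocentre and later removed without trace. Bromo sulfone 29 has one ring and one stereocentre fewer than 30. The forward step must favour intramolecular C-alkylation over oligomerisation.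

**Functional-group adjustment (29 ⇒ 28 ⇒ 27 ⇒ 26).** The bromide comes from allylic alcohol 28, this from silyl ether 27, and the sulfone from sulfide 26. Sulfur is carried as the sulfide through all carbonyl chemistry, because a β-sulfonyl ketone would lose sulfinate on any enolisation.

**Ring B at the aryl–oxygen bond (26 ⇒ 25).** Cutting C4–O instead would mean closing through a tertiary cation, which erases C4. C-alkylation of C4 at the ketal level would ask an sp3 organometallic to trap a tertiary oxocarbenium ion that easily loses a proton, and its facial bias would be caught between the C5 and C1' substituents. Cutting O–C(aryl) leaves C4 as a tertiary alcohol in 25, whose configuration can be set by acyclic stereocontrol and is carried over with retention. The forward reaction is an intramolecular aryl triflate etherification.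

**C4–CH3 (25 ⇒ 24).** With the long chain on the carbonyl group and methyl as the nucleophile, Felkin–Anh addition to ketone 24 gives the required C4 epimer. The opposite order of introduction would give the other epimer. The forward step must add to a hindered, enolisable ketone without touching the aryl triflate.

**C3–C4, union of the halves (24 ⇒ 6 + 21).** The C4 carbonyl carbon is the lactone carbon of 6. An alkyllithium 22 made from iodide 21 adds once (alkoxide 23), and the released phenoxide is triflated in the same flask. This turns the lactone oxygen into the leaving group needed above. Both partners are far simpler: 6 holds C1' and C5, 21 holds C1 and C9.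

**Template lactone (6 ⇒ 4 ⇒ 2 + 3 ⇒ 1).** The C5–C6 bond is cut back to lactone 4, where alkylation anti to the phenyl group sets C5. The C1'–phenyl bond is cut back to coumarin 2 and phenylboronic acid 3 (catalytic asymmetric conjugate addition), and 2 comes from 5,7-dihydroxycoumarin 1.

**Allyl unit and chain terminus (21 ⇒ 20 ⇒ 19 ⇒ 18 ⇒ 17 ⇒ 16).** The allyl unit is completed on the small fragment, not on the advanced material: the bond from C8 to its second CH2 terminus is cut back to enol triflate 17 of methyl ketone 16. The iodide comes from alcohol 20 after a silyl-group exchange (19, 18).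

**Cyclobutane (16 ⇒ 14 ⇒ 13 ⇒ 10 ⇒ 9 ⇒ 7 + 8).** The trans arrangement in 16 is reached by epimerising C9 next to the acetyl group of 14. The acetyl methyl group is cut back to lactone 13, which arises from enone 10 by oxidative cleavage of the cyclopentanone between its carbonyl and methylene carbons. The C1–C11 and C9–C10 bonds are cut back to silyloxy enone 7 and isobutene 8 ([2+2] photocycloaddition to 9). The silyloxy group of 7 serves only to set the absolute configuration and is then eliminated.

## Roads not taken

**Alternative 1:** The cut removes two bonds of ring A, so the arene is built last on ring B. The dianion of dimethyl 3-oxopentanedioate A2 would displace methanethiolate from ketene O,S-acetal A1 and then condense onto its ester, and enolisation would give diester A3.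
- Merits: no phenol protection and no electrophilic formylation near the methylidene group; both future formyl carbons arrive in place. In the end game this road is better than the chosen one, whose steps 22 and 23 expose the alkene to acid and to a chloroiminium electrophile.
- Weak points: A1 must already contain rings C and D and all five stereocentres on a dihydropyran that is a vinylogous carbonate. C1' is then a γ-position that a hydride base can epimerise, and ring B can open by β-elimination. Without the arene, nothing transmits C1' to C5 and C4. The esters of A3 still need reduction and re-oxidation, and ring C remains to be closed.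
- Comparison: the chosen plan sets against the better end game its stereochemical relay through the lactone template and a defined solution for ring C.

**Alternative 2:** The cut removes C9–C10 and C1–C11. Irradiation of cyclononenone A4 in isobutene 8 would give cyclobutane ketone A5 after base equilibration of C9.
- Merits: the cyclobutane comes from a gas in one step, and the ten-step enantiopure fragment of the chosen plan disappears. In step count this road is clearly shorter.
- Weak points: C1 cannot be corrected afterwards. Its configuration depends on which face of a flexible nine-membered enone is attacked, many bonds from the nearest stereocentre. Medium-ring enones isomerise on excitation and then add unselectively or dimerise; head-to-head adducts and quenching by the electron-rich arene are further risks. A4 itself still requires the nine-membered ring, and A5 needs a late methylenation beside an epimerisable centre.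
- Comparison: the chosen plan sets against the shorter route the certainty that C1 and C9 are fixed and checked before the halves are joined.

**Alternative 3:** The cut is C7–C8. Hydroboration of the C5 vinyl group of A6 and intramolecular B-alkyl Suzuki coupling with its enol triflate would give A7, which is the same compound as 31.
- Merits: no sulfone to oxidise and remove (two steps fewer after the union), near-neutral conditions, and the alkene arises directly. This is the closest competitor and is as good or better in step count.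
- Weak points: a vinyl group trans to phenyl on C5 cannot be introduced by a simple enolate alkylation of 4. Reductive elimination through a ten-membered palladacycle to a nine-membered ring is the least favourable ring size for this coupling, with β-hydride elimination and protodeboronation as exits. There is only one productive trajectory.
- Comparison: the chosen plan sets against it an irreversible alkylation with two equivalent trajectories, a single acidic site, and a sulfur atom that also allows polarity reversal at C6 if the closure fails (fallback below).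

Key step: step 20

Remark: C6 of 30 is formed without dependable control and is removed in step 21, so it is left without configuration in the name and SMILES of 30.

## Route

Step 1
Reactants: 1 5,7-dihydroxycoumarin
Product: 2 5,7-bis(methoxymethoxy)-2H-chromen-2-one
Conditions: MOMCl (2.6 equiv), iPr2NEt, CH2Cl2, 0 → 20 °C
Reagents that add atoms: chloromethyl methyl ether, COCCl
Why: O-alkylation of both phenols (Williamson type); the acetal ethers withstand the basic, organometallic and reductive steps ahead and leave under mild acid.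

Step 2
Reactants: 2 5,7-bis(methoxymethoxy)-2H-chromen-2-one; 3 phenylboronic acid
Product: 4 (4S)-5,7-bis(methoxymethoxy)-4-phenyl-3,4-dihydro-2H-chromen-2-one
Conditions: 3 (5 equiv), Rh(acac)(C2H4)2 (3 mol%), (S)-SEGPHOS (3.3 mol%), dioxane–H2O 10:1, 60 °C
Reagents that add atoms: none
Why: Hayashi–Miyaura asymmetric 1,4-addition of an arylrhodium species to the coumarin double bond sets C1'; (S)-SEGPHOS is the enantiomer expected by analogy to give the 4S lactone (to be confirmed), and the peri alkoxy group may demand a larger excess of 3.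

Step 3
Reactants: 4 (4S)-5,7-bis(methoxymethoxy)-4-phenyl-3,4-dihydro-2H-chromen-2-one
Product: 6 (3R,4S)-5,7-bis(methoxymethoxy)-4-phenyl-3-[(phenylsulfanyl)methyl]-3,4-dihydro-2H-chromen-2-one, via silyl ketene acetal 5 (not isolated)
Conditions: LiN(SiMe3)2, Me3SiCl, THF, −78 °C; then PhSCH2Cl, ZnBr2 (10 mol%), CH2Cl2, 0 → 20 °C
Reagents that add atoms: chloromethyl phenyl sulfide, ClCSc1ccccc1
Why: ZnBr2-catalysed phenylthiomethylation of an O-silyl ketene acetal (alkylation by a thionium ion); the electrophile should enter anti to the pseudo-axial phenyl group, giving the 3,4-trans lactone, which is also the more stable epimer, and this sets C5.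

Step 4
Reactants: 7 (4R)-4-[(tert-butyldimethylsilyl)oxy]cyclopent-2-en-1-one; 8 isobutene
Product: 9 (1S,4R,5S)-4-[(tert-butyldimethylsilyl)oxy]-6,6-dimethylbicyclo[3.2.0]heptan-2-one
Conditions: hν (λ > 300 nm, Pyrex), 8 (excess), CH2Cl2, −70 °C
Reagents that add atoms: none
Why: enone–alkene [2+2] photocycloaddition; head-to-tail orientation (CMe2 on the β-carbon) is the normal outcome for isobutene, and addition anti to the silyloxy group, the usual preference of 4-oxygenated cyclopentenones, fixes both ring-fusion carbons (later C1 and C9); minor isomers are removed by chromatography.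

Step 5
Reactants: 9 (1S,4R,5S)-4-[(tert-butyldimethylsilyl)oxy]-6,6-dimethylbicyclo[3.2.0]heptan-2-one
Product: 10 (1S,5S)-6,6-dimethylbicyclo[3.2.0]hept-3-en-2-one
Conditions: DBU, CH2Cl2, 0 → 20 °C
Reagents that add atoms: none
Why: E1cB β-elimination of the silyloxy group; the auxiliary stereocentre is erased once it has done its work.

Step 6
Reactants: 10 (1S,5S)-6,6-dimethylbicyclo[3.2.0]hept-3-en-2-one
Product: 13 (1S,6S)-7,7-dimethyl-3-oxabicyclo[4.2.0]octan-2-one, via silyl enol ether 11 (not isolated), via hydroxy acid 12 (not isolated)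
Conditions: Et3SiH, RhCl(PPh3)3 (1 mol%), CH2Cl2, 40 °C; then O3, CH2Cl2–MeOH, −78 °C; NaBH4, −78 → 20 °C; then 1 M HCl
Reagents that add atoms: ozone, [O-][O+]=O
Why: rhodium-catalysed 1,4-hydrosilylation places the enol ether double bond regiospecifically between the carbonyl carbon and the former α-carbon; ozonolysis of silyl enol ethers with borohydride work-up gives ω-hydroxy acids, and the cis acid 12 lactonises on acidification.

Step 7
Reactants: 13 (1S,6S)-7,7-dimethyl-3-oxabicyclo[4.2.0]octan-2-one
Product: 14 1-[(1S,2S)-2-(2-hydroxyethyl)-3,3-dimethylcyclobutyl]ethan-1-one (in equilibrium with its cyclic hemiketal)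
Conditions: MeLi (1.05 equiv), THF, −78 °C; NH4Cl (aq), −78 °C
Reagents that add atoms: methyllithium, [Li]C
Why: single addition of an organolithium to a δ-lactone, whose tetrahedral lithium alkoxide persists at −78 °C until the cold quench.

Step 8
Reactants: 14 1-[(1S,2S)-2-(2-hydroxyethyl)-3,3-dimethylcyclobutyl]ethan-1-one
Product: 16 1-[(1R,2S)-2-{2-[(tert-butyldimethylsilyl)oxy]ethyl}-3,3-dimethylcyclobutyl]ethan-1-one, via cis ketone 15 (not isolated)
Conditions: TBSCl, imidazole, CH2Cl2, 20 °C; then NaOMe, MeOH, 40 °C
Reagents that add atoms: tert-butyl(chloro)dimethylsilane, CC(C)(C)[Si](C)(C)Cl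
Why: silylation traps the open-chain hydroxy ketone, and equilibration through the enolate then moves the acetyl-bearing carbon (C9) to the trans arrangement, the more stable 1,2-disubstituted cyclobutane; any remaining cis isomer is resubmitted.

Step 9
Reactants: 16 1-[(1R,2S)-2-{2-[(tert-butyldimethylsilyl)oxy]ethyl}-3,3-dimethylcyclobutyl]ethan-1-one
Product: 17 1-[(1R,2S)-2-{2-[(tert-butyldimethylsilyl)oxy]ethyl}-3,3-dimethylcyclobutyl]ethenyl trifluoromethanesulfonate
Conditions: KN(SiMe3)2, THF, −78 °C; then PhNTf2, −78 → 0 °C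
Reagents that add atoms: N-phenylbis(trifluoromethanesulfonimide), O=S(=O)(N(c1ccccc1)S(=O)(=O)C(F)(F)F)C(F)(F)F
Why: kinetic deprotonation of a methyl ketone at the methyl group and O-triflation of the enolate; the ring methine is not touched, so the trans configuration is kept.

Step 10
Reactants: 17 1-[(1R,2S)-2-{2-[(tert-butyldimethylsilyl)oxy]ethyl}-3,3-dimethylcyclobutyl]ethenyl trifluoromethanesulfonate
Product: 18 2-[(1R,2S)-2-{2-[(tert-butyldimethylsilyl)oxy]ethyl}-3,3-dimethylcyclobutyl]prop-2-en-1-ol
Conditions: Bu3SnCH2OH, Pd(PPh3)4 (5 mol%), LiCl, dioxane, 95 °C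
Reagents that add atoms: (tributylstannyl)methanol, CCCC[Sn](CCCC)(CCCC)CO
Why: Stille coupling of an enol triflate with a hydroxymethylstannane installs the second allyl terminus and its oxygen in one operation.

Step 11
Reactants: 18 2-[(1R,2S)-2-{2-[(tert-butyldimethylsilyl)oxy]ethyl}-3,3-dimethylcyclobutyl]prop-2-en-1-ol
Product: 19 tert-butyl({2-[(1R,2S)-2-{2-[(tert-butyldimethylsilyl)oxy]ethyl}-3,3-dimethylcyclobutyl]prop-2-en-1-yl}oxy)diphenylsilane
Conditions: TBDPSCl, imidazole, CH2Cl2, 20 °C
Reagents that add atoms: tert-butyl(chloro)diphenylsilane, CC(C)(C)[Si](Cl)(c1ccccc1)c1ccccc1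
Why: silylation of the primary allylic alcohol with a group that outlasts the acid of step 12 and the organometallic steps 14 to 16.

Step 12
Reactants: 19 tert-butyl({2-[(1R,2S)-2-{2-[(tert-butyldimethylsilyl)oxy]ethyl}-3,3-dimethylcyclobutyl]prop-2-en-1-yl}oxy)diphenylsilane
Product: 20 2-[(1S,4R)-4-(3-{[tert-butyl(diphenyl)silyl]oxy}prop-1-en-2-yl)-2,2-dimethylcyclobutyl]ethan-1-ol
Conditions: PPTS (0.2 equiv), MeOH, 20 °C
Reagents that add atoms: none
Why: acid-catalysed methanolysis removes a primary tert-butyldimethylsilyl ether much faster than a tert-butyldiphenylsilyl ether.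

Step 13
Reactants: 20 2-[(1S,4R)-4-(3-{[tert-butyl(diphenyl)silyl]oxy}prop-1-en-2-yl)-2,2-dimethylcyclobutyl]ethan-1-ol
Product: 21 tert-butyl({2-[(1R,2S)-2-(2-iodoethyl)-3,3-dimethylcyclobutyl]prop-2-en-1-yl}oxy)diphenylsilane
Conditions: I2, PPh3, imidazole, CH2Cl2, 0 → 20 °C
Reagents that add atoms: iodine, II
Why: Appel-type iodination of a primary alcohol through its alkoxyphosphonium salt.

Step 14
Reactants: 21 tert-butyl({2-[(1R,2S)-2-(2-iodoethyl)-3,3-dimethylcyclobutyl]prop-2-en-1-yl}oxy)diphenylsilane; 6 (3R,4S)-5,7-bis(methoxymethoxy)-4-phenyl-3-[(phenylsulfanyl)methyl]-3,4-dihydro-2H-chromen-2-one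
Product: 24 2-[(1S,2R)-5-[(1S,4R)-4-(3-{[tert-butyl(diphenyl)silyl]oxy}prop-1-en-2-yl)-2,2-dimethylcyclobutyl]-3-oxo-1-phenyl-2-[(phenylsulfanyl)methyl]pentyl]-3,5-bis(methoxymethoxy)phenyl trifluoromethanesulfonate, via organolithium 22 (not isolated), via lithium hemiketal alkoxide 23 (not isolated)
Conditions: 21, t-BuLi (2.05 equiv), Et2O–pentane, −78 °C; then 6 (1.2 equiv), THF, −78 °C; then PhNTf2, −78 → 20 °C
Reagents that add atoms: N-phenylbis(trifluoromethanesulfonimide), O=S(=O)(N(c1ccccc1)S(=O)(=O)C(F)(F)F)C(F)(F)F
Why: iodine–lithium exchange and addition of the primary alkyllithium to the aryl lactone form the C3–C4 bond; alkoxide 23 opens to the ketone phenoxide, which is O-triflated in the same flask, so the lactone oxygen becomes a leaving group. No stereocentre is formed or touched at −78 °C.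

Step 15
Reactants: 24 the keto aryl triflate of step 14
Product: 25 2-[(1S,2R,3S)-5-[(1S,4R)-4-(3-{[tert-butyl(diphenyl)silyl]oxy}prop-1-en-2-yl)-2,2-dimethylcyclobutyl]-3-hydroxy-3-methyl-1-phenyl-2-[(phenylsulfanyl)methyl]pentyl]-3,5-bis(methoxymethoxy)phenyl trifluoromethanesulfonate
Conditions: MeMgBr (3 equiv), CeCl3 (3 equiv), THF, −78 → −40 °C
Reagents that add atoms: methylmagnesium bromide, C[Mg]Br
Why: organocerium-type 1,2-addition to a hindered, enolisable ketone; Felkin–Anh attack anti to the diarylmethyl group on C5, and equally the chelate model through the sulfide sulfur, place the methyl group so that C4 takes the configuration of the target.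

Step 16
Reactants: 25 the tertiary alcohol of step 15
Product: 26 (2S,3R,4S)-2-{2-[(1S,4R)-4-(3-{[tert-butyl(diphenyl)silyl]oxy}prop-1-en-2-yl)-2,2-dimethylcyclobutyl]ethyl}-5,7-bis(methoxymethoxy)-2-methyl-4-phenyl-3-[(phenylsulfanyl)methyl]-3,4-dihydro-2H-chromene
Conditions: Pd(OAc)2 (5 mol%), 2-(di-tert-butylphosphino)-1,1'-binaphthyl (6 mol%), Cs2CO3, toluene, 80 °C
Reagents that add atoms: none
Why: intramolecular Buchwald–Hartwig-type C–O coupling of a tertiary alkoxide with an aryl triflate closes ring B; the carbinol C–O bond is not broken, so C4 is carried over with retention, and a tertiary alkoxide has no hydrogen on the carbinol carbon through which the palladium alkoxide could decompose.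

Step 17
Reactants: 26 the chroman sulfide of step 16
Product: 27 (2S,3R,4S)-2-{2-[(1S,4R)-4-(3-{[tert-butyl(diphenyl)silyl]oxy}prop-1-en-2-yl)-2,2-dimethylcyclobutyl]ethyl}-5,7-bis(methoxymethoxy)-2-methyl-4-phenyl-3-[(phenylsulfonyl)methyl]-3,4-dihydro-2H-chromene
Conditions: (NH4)6Mo7O24·4H2O (10 mol%), 30% H2O2, EtOH, 0 → 20 °C
Reagents that add atoms: hydrogen peroxide, OO
Why: molybdate-catalysed oxidation of a sulfide to the sulfone, a method that spares unactivated alkenes, silyl ethers and acetal ethers.

Step 18
Reactants: 27 the sulfone silyl ether of step 17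
Product: 28 2-[(1R,2S)-2-{2-[(2S,3R,4S)-5,7-bis(methoxymethoxy)-2-methyl-4-phenyl-3-[(phenylsulfonyl)methyl]-3,4-dihydro-2H-chromen-2-yl]ethyl}-3,3-dimethylcyclobutyl]prop-2-en-1-ol
Conditions: Bu4NF, THF, 0 → 20 °C
Reagents that add atoms: none
Why: fluoride cleavage of the silyl ether; the sulfone and the acetal ethers are inert.

Step 19
Reactants: 28 the allylic alcohol of step 18
Product: 29 (2S,3R,4S)-2-{2-[(1S,4R)-4-(3-bromoprop-1-en-2-yl)-2,2-dimethylcyclobutyl]ethyl}-5,7-bis(methoxymethoxy)-2-methyl-4-phenyl-3-[(phenylsulfonyl)methyl]-3,4-dihydro-2H-chromene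
Conditions: CBr4, PPh3, 2,6-lutidine, CH2Cl2, 0 °C
Reagents that add atoms: carbon tetrabromide, BrC(Br)(Br)Br
Why: Appel bromination of a primary allylic alcohol; the two allyl termini are equivalent, so direct and transposed displacement give the same bromide, and the buffer protects the acetal ethers.

Step 20
Reactants: 29 the bromo sulfone of step 19
Product: 30 the C6-phenylsulfonyl derivative of 31 (ring-C numbering; 1S,4S,5R,9R,1'S; both C6 epimers)
Conditions: LiN(SiMe3)2 (3 equiv), THF, 0 → 20 °C, 29 added over 10 h (final 1 mM)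
Reagents that add atoms: none
Why: The amide base removes a proton from C6, the methylene group next to the phenylsulfonyl group and the only carbon acid within its reach, and the lithium carbanion displaces bromide from the allyl unit on C9, forming C6–C7. The closest known reaction type is the intramolecular alkylation of sulfone-stabilised carbanions by allylic halides used for medium and large carbocycles. Ring C closes in the 9-exo-tet mode (SN2 at the CH2Br carbon); the transposed SN2′ attack at the methylidene carbon (formally 9-endo-trig) forms the same bond and the same alkene because the two termini are equivalent. C6 becomes a stereocentre that no element of the substrate is relied on to control; excess base may equilibrate it, and step 21 removes it. The selectivity needed is ring closure over oligomerisation and over N-alkylation of the base. Slow addition into excess base keeps the bromide dilute, the trans-disposed chains on C4 and C5 of ring B and the trans-cyclobutane keep the two reacting ends on the same flank, and every encounter of the carbanion with either allyl terminus is productive. No other stereocentre is at risk, since C5 and C1' carry no acidifying group and the carbanion has no β-leaving group.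

Step 21
Reactants: 30 the cyclised sulfone of step 20
Product: 31 the bis(methoxymethyl) ether of the deformyl target (tetracycle of 33 without formyl groups, both phenols as methoxymethyl ethers; 1S,4S,5R,9R,1'S)
Conditions: Mg, MeOH, 20 → 50 °C
Reagents that add atoms: none
Why: dissolving-metal desulfonylation of an alkyl phenyl sulfone (electron transfer, loss of benzenesulfinate, reduction of the radical to the carbanion, protonation); both C6 epimers converge on 31, and the transient homoallyl radical has no more stable rearranged form.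

Step 22
Reactants: 31 the bis(methoxymethyl) ether of step 21
Product: 32 the deformyl target (5,7-diol on ring A; 1S,4S,5R,9R,1'S)
Conditions: 2 M HCl, MeOH–THF, 40 °C
Reagents that add atoms: none
Why: acid-catalysed acetal exchange removes both aryl methoxymethyl ethers under conditions too mild to protonate a 1,1-disubstituted alkene or to ionise the tertiary aryl ether.

Step 23
Reactants: 32 the deformyl target
Product: 33 target CNP0253700.1 (1S,4S,5R,9R,1'S)
Conditions: POCl3, DMF, EtOAc, 0 → 20 °C; then H2O, NaOAc, 50 °C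
Reagents that add atoms: N,N-dimethylformamide, CN(C)C=O; water, O
Why: Vilsmeier–Haack formylation; a phloroglucinol-type ring is activated enough for both of its free positions to react, as in the twofold formylation of phloroglucinol itself, while the isolated alkene is far less nucleophilic.

## Compound list

1 | 5,7-dihydroxycoumarin | O=c1ccc2c(O)cc(O)cc2o1 | starting material
2 | 5,7-bis(methoxymethoxy)-2H-chromen-2-one | O=c1ccc2c(OCOC)cc(OCOC)cc2o1 | intermediate
3 | phenylboronic acid | OB(O)c1ccccc1 | starting material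
4 | (4S)-5,7-bis(methoxymethoxy)-4-phenyl-3,4-dihydro-2H-chromen-2-one | O=C1C[C@@H](c2ccccc2)c2c(OCOC)cc(OCOC)cc2O1 | intermediate
5 | {[(4S)-5,7-bis(methoxymethoxy)-4-phenyl-4H-chromen-2-yl]oxy}trimethylsilane | C[Si](C)(C)OC1=C[C@@H](c2ccccc2)c2c(OCOC)cc(OCOC)cc2O1 | intermediate (not isolated)
6 | (3R,4S)-5,7-bis(methoxymethoxy)-4-phenyl-3-[(phenylsulfanyl)methyl]-3,4-dihydro-2H-chromen-2-one | c1ccccc1SC[C@@H]1[C@@H](c2ccccc2)c2c(OCOC)cc(OCOC)cc2OC1=O | intermediate
7 | (4R)-4-[(tert-butyldimethylsilyl)oxy]cyclopent-2-en-1-one | O=C1C[C@@H](O[Si](C)(C)C(C)(C)C)C=C1 | starting material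
8 | isobutene (2-methylprop-1-ene) | C=C(C)C | starting material
9 | (1S,4R,5S)-4-[(tert-butyldimethylsilyl)oxy]-6,6-dimethylbicyclo[3.2.0]heptan-2-one | O=C1C[C@@H](O[Si](C)(C)C(C)(C)C)[C@H]2[C@@H]1CC2(C)C | intermediate
10 | (1S,5S)-6,6-dimethylbicyclo[3.2.0]hept-3-en-2-one | O=C1C=C[C@H]2[C@@H]1CC2(C)C | intermediate
11 | {[(1S,5S)-6,6-dimethylbicyclo[3.2.0]hept-2-en-2-yl]oxy}triethylsilane | CC[Si](CC)(CC)OC1=CC[C@H]2[C@@H]1CC2(C)C | intermediate (not isolated)
12 | (1S,2S)-2-(2-hydroxyethyl)-3,3-dimethylcyclobutane-1-carboxylic acid | OCC[C@H]1[C@@H](C(=O)O)CC1(C)C | intermediate (not isolated)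
13 | (1S,6S)-7,7-dimethyl-3-oxabicyclo[4.2.0]octan-2-one | O=C1OCC[C@H]2[C@@H]1CC2(C)C | intermediate
14 | 1-[(1S,2S)-2-(2-hydroxyethyl)-3,3-dimethylcyclobutyl]ethan-1-one (open form of the hemiketal) | OCC[C@H]1[C@@H](C(C)=O)CC1(C)C | intermediate
15 | 1-[(1S,2S)-2-{2-[(tert-butyldimethylsilyl)oxy]ethyl}-3,3-dimethylcyclobutyl]ethan-1-one | CC(C)(C)[Si](C)(C)OCC[C@H]1[C@@H](C(C)=O)CC1(C)C | intermediate (not isolated)
16 | 1-[(1R,2S)-2-{2-[(tert-butyldimethylsilyl)oxy]ethyl}-3,3-dimethylcyclobutyl]ethan-1-one | CC(C)(C)[Si](C)(C)OCC[C@H]1[C@H](C(C)=O)CC1(C)C | intermediate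
17 | 1-[(1R,2S)-2-{2-[(tert-butyldimethylsilyl)oxy]ethyl}-3,3-dimethylcyclobutyl]ethenyl trifluoromethanesulfonate | CC(C)(C)[Si](C)(C)OCC[C@H]1[C@H](C(=C)OS(=O)(=O)C(F)(F)F)CC1(C)C | intermediate
18 | 2-[(1R,2S)-2-{2-[(tert-butyldimethylsilyl)oxy]ethyl}-3,3-dimethylcyclobutyl]prop-2-en-1-ol | CC(C)(C)[Si](C)(C)OCC[C@H]1[C@H](C(=C)CO)CC1(C)C | intermediate
19 | tert-butyl({2-[(1R,2S)-2-{2-[(tert-butyldimethylsilyl)oxy]ethyl}-3,3-dimethylcyclobutyl]prop-2-en-1-yl}oxy)diphenylsilane | CC(C)(C)[Si](C)(C)OCC[C@H]1[C@H](C(=C)CO[Si](c2ccccc2)(c2ccccc2)C(C)(C)C)CC1(C)C | intermediate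
20 | 2-[(1S,4R)-4-(3-{[tert-butyl(diphenyl)silyl]oxy}prop-1-en-2-yl)-2,2-dimethylcyclobutyl]ethan-1-ol | OCC[C@H]1[C@H](C(=C)CO[Si](c2ccccc2)(c2ccccc2)C(C)(C)C)CC1(C)C | intermediate
21 | tert-butyl({2-[(1R,2S)-2-(2-iodoethyl)-3,3-dimethylcyclobutyl]prop-2-en-1-yl}oxy)diphenylsilane | ICC[C@H]1[C@H](C(=C)CO[Si](c2ccccc2)(c2ccccc2)C(C)(C)C)CC1(C)C | intermediate
22 | {2-[(1S,4R)-4-(3-{[tert-butyl(diphenyl)silyl]oxy}prop-1-en-2-yl)-2,2-dimethylcyclobutyl]ethyl}lithium | [Li]CC[C@H]1[C@H](C(=C)CO[Si](c2ccccc2)(c2ccccc2)C(C)(C)C)CC1(C)C | intermediate (not isolated)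
23 | lithium (3R,4S)-2-{2-[(1S,4R)-4-(3-{[tert-butyl(diphenyl)silyl]oxy}prop-1-en-2-yl)-2,2-dimethylcyclobutyl]ethyl}-5,7-bis(methoxymethoxy)-4-phenyl-3-[(phenylsulfanyl)methyl]-3,4-dihydro-2H-chromen-2-olate (both C2 epimers) | c1ccccc1SC[C@@H]1[C@@H](c2ccccc2)c2c(OCOC)cc(OCOC)cc2OC1(O[Li])CC[C@H]1[C@H](C(=C)CO[Si](c2ccccc2)(c2ccccc2)C(C)(C)C)CC1(C)C | intermediate (not isolated)
24 | 2-[(1S,2R)-5-[(1S,4R)-4-(3-{[tert-butyl(diphenyl)silyl]oxy}prop-1-en-2-yl)-2,2-dimethylcyclobutyl]-3-oxo-1-phenyl-2-[(phenylsulfanyl)methyl]pentyl]-3,5-bis(methoxymethoxy)phenyl trifluoromethanesulfonate | c1ccccc1SC[C@H]([C@@H](c2ccccc2)c2c(OCOC)cc(OCOC)cc2OS(=O)(=O)C(F)(F)F)C(=O)CC[C@H]1[C@H](C(=C)CO[Si](c2ccccc2)(c2ccccc2)C(C)(C)C)CC1(C)C | intermediate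
25 | 2-[(1S,2R,3S)-5-[(1S,4R)-4-(3-{[tert-butyl(diphenyl)silyl]oxy}prop-1-en-2-yl)-2,2-dimethylcyclobutyl]-3-hydroxy-3-methyl-1-phenyl-2-[(phenylsulfanyl)methyl]pentyl]-3,5-bis(methoxymethoxy)phenyl trifluoromethanesulfonate | c1ccccc1SC[C@H]([C@@H](c2ccccc2)c2c(OCOC)cc(OCOC)cc2OS(=O)(=O)C(F)(F)F)[C@@](C)(O)CC[C@H]1[C@H](C(=C)CO[Si](c2ccccc2)(c2ccccc2)C(C)(C)C)CC1(C)C | intermediate
26 | (2S,3R,4S)-2-{2-[(1S,4R)-4-(3-{[tert-butyl(diphenyl)silyl]oxy}prop-1-en-2-yl)-2,2-dimethylcyclobutyl]ethyl}-5,7-bis(methoxymethoxy)-2-methyl-4-phenyl-3-[(phenylsulfanyl)methyl]-3,4-dihydro-2H-chromene | c1ccccc1SC[C@@H]1[C@@H](c2ccccc2)c2c(OCOC)cc(OCOC)cc2O[C@@]1(C)CC[C@H]1[C@H](C(=C)CO[Si](c2ccccc2)(c2ccccc2)C(C)(C)C)CC1(C)C | intermediate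
27 | (2S,3R,4S)-2-{2-[(1S,4R)-4-(3-{[tert-butyl(diphenyl)silyl]oxy}prop-1-en-2-yl)-2,2-dimethylcyclobutyl]ethyl}-5,7-bis(methoxymethoxy)-2-methyl-4-phenyl-3-[(phenylsulfonyl)methyl]-3,4-dihydro-2H-chromene | O=S(=O)(C[C@@H]1[C@@H](c2ccccc2)c2c(OCOC)cc(OCOC)cc2O[C@@]1(C)CC[C@H]1[C@H](C(=C)CO[Si](c2ccccc2)(c2ccccc2)C(C)(C)C)CC1(C)C)c1ccccc1 | intermediate
28 | 2-[(1R,2S)-2-{2-[(2S,3R,4S)-5,7-bis(methoxymethoxy)-2-methyl-4-phenyl-3-[(phenylsulfonyl)methyl]-3,4-dihydro-2H-chromen-2-yl]ethyl}-3,3-dimethylcyclobutyl]prop-2-en-1-ol | O=S(=O)(C[C@@H]1[C@@H](c2ccccc2)c2c(OCOC)cc(OCOC)cc2O[C@@]1(C)CC[C@H]1[C@H](C(=C)CO)CC1(C)C)c1ccccc1 | intermediate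
29 | (2S,3R,4S)-2-{2-[(1S,4R)-4-(3-bromoprop-1-en-2-yl)-2,2-dimethylcyclobutyl]ethyl}-5,7-bis(methoxymethoxy)-2-methyl-4-phenyl-3-[(phenylsulfonyl)methyl]-3,4-dihydro-2H-chromene | O=S(=O)(C[C@@H]1[C@@H](c2ccccc2)c2c(OCOC)cc(OCOC)cc2O[C@@]1(C)CC[C@H]1[C@H](C(=C)CBr)CC1(C)C)c1ccccc1 | intermediate
30 | C6-phenylsulfonyl derivative of 31 (1S,4S,5R,9R,1'S; both C6 epimers) | C=C1CC(S(=O)(=O)c3ccccc3)[C@@H]2[C@@H](c3ccccc3)c3c(OCOC)cc(OCOC)cc3O[C@@]2(C)CC[C@H]2[C@H]1CC2(C)C | intermediate
31 | bis(methoxymethyl) ether of the deformyl target (1S,4S,5R,9R,1'S) | C=C1CC[C@@H]2[C@@H](c3ccccc3)c3c(OCOC)cc(OCOC)cc3O[C@@]2(C)CC[C@H]2[C@H]1CC2(C)C | intermediate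
32 | deformyl target, ring A as the 5,7-diol (1S,4S,5R,9R,1'S) | C=C1CC[C@@H]2[C@@H](c3ccccc3)c3c(O)cc(O)cc3O[C@@]2(C)CC[C@H]2[C@H]1CC2(C)C | intermediate
33 | CNP0253700.1 (1S,4S,5R,9R,1'S) | C=C1CC[C@@H]2[C@@H](c3ccccc3)c3c(O)c(C=O)c(O)c(C=O)c3O[C@@]2(C)CC[C@H]2[C@H]1CC2(C)C | target

## Step count and least certain steps

Total: 23 steps. Longest linear sequence: 20 steps (7 → 33 through steps 4–13 and 14–23); the branch from 1 contributes steps 1–3.

**Step 20 (key step).** The most likely failure is intermolecular alkylation outrunning closure of the strained nine-membered ring, or incomplete deprotonation so that the bromide is consumed by the amide base. The fallback keeps the C6–C7 bond but reverses its polarity, sets out from 26 and returns at 31: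
- Bu4NF gives the allylic alcohol F1, and CBr4/PPh3 the allylic bromide F2.
- One equivalent of mCPBA at −78 °C gives the sulfoxide F3.
- Pummerer rearrangement ((CF3CO)2O, 2,6-lutidine, then aqueous NaHCO3) gives the C6 aldehyde F4.
- CrCl2 in THF at high dilution turns the bromide into an allylchromium species that adds to the aldehyde (Nozaki–Hiyama–Kishi-type allylation, again indifferent to which allyl terminus reacts), closing ring C as the C6 alcohol F5.
- 1,1'-Thiocarbonyldiimidazole gives the O-alkyl imidazole-1-carbothioate F6, and Bu3SnH/AIBN (Barton–McCombie deoxygenation) gives 31.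
- F4 is a β-aryloxy aldehyde and must be kept away from base.

**Step 16.** The most likely failure is slow C–O reductive elimination from a crowded arylpalladium tertiary alkoxide, so that reduction or hydrolysis of the triflate takes over. The fallback sets out from 25 and returns at 26: triflate-to-bromide exchange (Pd2(dba)3, tBuBrettPhos, KBr) gives the aryl bromide F7, and copper-mediated Ullmann etherification (CuI, 2,2'-bipyridine, KOt-Bu, DMF, 120 °C) closes the ring. This type of closure is known for closely related tertiary alcohol/aryl bromide pairs.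

**Step 14.** The most likely failure is deprotonation of 6 at C5 by the alkyllithium with loss of thiophenolate, or a second addition to the released ketone; both waste the ten-step fragment. The fallback sets out from 6 and returns at 24: Me(MeO)NH·HCl/AlMe3 opens the lactone to the phenol Weinreb amide F8, which is triflated at once (PhNTf2, Et3N) to the aryl triflate Weinreb amide F9. The Grignard reagent made from 22 with MgBr2·OEt2 then adds once.

**Step 15.** The most likely failure is erosion or reversal of facial selectivity, because cerium or magnesium bridged between the carbonyl oxygen and an aryl ether oxygen can present the other face. The fallback exchanges the two carbon nucleophiles, sets out from 6 and returns at 25: MeLi at −78 °C and then PhNTf2 give the methyl ketone F10, and the organocerium reagent made from 22 and CeCl3 is added to it. This gives 25 if the intrinsic preference is the reverse of the Felkin–Anh one. If the preference is only weak, the C4 epimers are separated after ring closure, at 26.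

**Step 23.** The most likely failure is attack of the chloroiminium electrophile or of HCl on the methylidene group, or stalling after the first formylation. The fallback keeps the acetal ethers as directing groups, sets out from 31 and returns at 33:
- n-BuLi/TMEDA then DMF gives the monoaldehyde F11 (lithiation between the two acetal ethers).
- Protection in the flask as the α-amino alkoxide with LiN(Me)CH2CH2NMe2, a second lithiation with n-BuLi at the remaining ring-A position, and DMF give the dialdehyde F12.
- HCl in MeOH removes both methoxymethyl groups.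

## Further compounds

F1 | step 20 | 2-[(1R,2S)-2-{2-[(2S,3R,4S)-5,7-bis(methoxymethoxy)-2-methyl-4-phenyl-3-[(phenylsulfanyl)methyl]-3,4-dihydro-2H-chromen-2-yl]ethyl}-3,3-dimethylcyclobutyl]prop-2-en-1-ol | c1ccccc1SC[C@@H]1[C@@H](c2ccccc2)c2c(OCOC)cc(OCOC)cc2O[C@@]1(C)CC[C@H]1[C@H](C(=C)CO)CC1(C)C
F2 | step 20 | (2S,3R,4S)-2-{2-[(1S,4R)-4-(3-bromoprop-1-en-2-yl)-2,2-dimethylcyclobutyl]ethyl}-5,7-bis(methoxymethoxy)-2-methyl-4-phenyl-3-[(phenylsulfanyl)methyl]-3,4-dihydro-2H-chromene | c1ccccc1SC[C@@H]1[C@@H](c2ccccc2)c2c(OCOC)cc(OCOC)cc2O[C@@]1(C)CC[C@H]1[C@H](C(=C)CBr)CC1(C)C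
F3 | step 20 | phenylsulfinyl analogue of F2 (sulfoxide, both sulfur epimers) | O=S(C[C@@H]1[C@@H](c2ccccc2)c2c(OCOC)cc(OCOC)cc2O[C@@]1(C)CC[C@H]1[C@H](C(=C)CBr)CC1(C)C)c1ccccc1
F4 | step 20 | (2S,3R,4S)-2-{2-[(1S,4R)-4-(3-bromoprop-1-en-2-yl)-2,2-dimethylcyclobutyl]ethyl}-5,7-bis(methoxymethoxy)-2-methyl-4-phenyl-3,4-dihydro-2H-chromene-3-carbaldehyde | O=C[C@@H]1[C@@H](c2ccccc2)c2c(OCOC)cc(OCOC)cc2O[C@@]1(C)CC[C@H]1[C@H](C(=C)CBr)CC1(C)C
F5 | step 20 | C6 alcohol of 31 (ring-C numbering; both C6 epimers) | C=C1CC(O)[C@@H]2[C@@H](c3ccccc3)c3c(OCOC)cc(OCOC)cc3O[C@@]2(C)CC[C@H]2[C@H]1CC2(C)C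
F6 | step 20 | O-(C6 of 31) imidazole-1-carbothioate | C=C1CC(OC(=S)n3ccnc3)[C@@H]2[C@@H](c3ccccc3)c3c(OCOC)cc(OCOC)cc3O[C@@]2(C)CC[C@H]2[C@H]1CC2(C)C
F7 | step 16 | aryl bromide analogue of 25 (bromine in place of the triflate group) | c1ccccc1SC[C@H]([C@@H](c2ccccc2)c2c(OCOC)cc(OCOC)cc2Br)[C@@](C)(O)CC[C@H]1[C@H](C(=C)CO[Si](c2ccccc2)(c2ccccc2)C(C)(C)C)CC1(C)C
F8 | step 14 | (2R,3S)-3-[2-hydroxy-4,6-bis(methoxymethoxy)phenyl]-N-methoxy-N-methyl-3-phenyl-2-[(phenylsulfanyl)methyl]propanamide | c1ccccc1SC[C@H]([C@@H](c2ccccc2)c2c(OCOC)cc(OCOC)cc2O)C(=O)N(C)OC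
F9 | step 14 | aryl trifluoromethanesulfonate of F8 | c1ccccc1SC[C@H]([C@@H](c2ccccc2)c2c(OCOC)cc(OCOC)cc2OS(=O)(=O)C(F)(F)F)C(=O)N(C)OC
F10 | step 15 | 3,5-bis(methoxymethoxy)-2-[(1S,2R)-3-oxo-1-phenyl-2-[(phenylsulfanyl)methyl]butyl]phenyl trifluoromethanesulfonate | c1ccccc1SC[C@H]([C@@H](c2ccccc2)c2c(OCOC)cc(OCOC)cc2OS(=O)(=O)C(F)(F)F)C(C)=O
F11 | step 23 | monoaldehyde of 31 (formyl group between the two methoxymethoxy groups) | C=C1CC[C@@H]2[C@@H](c3ccccc3)c3c(OCOC)c(C=O)c(OCOC)cc3O[C@@]2(C)CC[C@H]2[C@H]1CC2(C)C
F12 | step 23 | bis(methoxymethyl) ether of 33 | C=C1CC[C@@H]2[C@@H](c3ccccc3)c3c(OCOC)c(C=O)c(OCOC)c(C=O)c3O[C@@]2(C)CC[C@H]2[C@H]1CC2(C)C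
A1 | alternative 1 | ring-B ketene O,S-acetal ester (methyl 2-(methylsulfanyl)-4-phenyl-4H-pyran-3-carboxylate unit fused to rings C and D) | C=C1CC[C@@H]2[C@@H](c3ccccc3)C(C(=O)OC)=C(SC)O[C@@]2(C)CC[C@H]2[C@H]1CC2(C)C
A2 | alternative 1 | dimethyl 3-oxopentanedioate | COC(=O)CC(=O)CC(=O)OC
A3 | alternative 1 | target with both formyl groups replaced by methyl ester groups | C=C1CC[C@@H]2[C@@H](c3ccccc3)c3c(O)c(C(=O)OC)c(O)c(C(=O)OC)c3O[C@@]2(C)CC[C@H]2[C@H]1CC2(C)C
A4 | alternative 2 | ring-B-fused (Z)-cyclonon-2-enone (C8 ketone, C9=C1 alkene), phenols as methoxymethyl ethers | O=C1CC[C@@H]2[C@@H](c3ccccc3)c3c(OCOC)cc(OCOC)cc3O[C@@]2(C)CC/C=C\1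
A5 | alternative 2 | protected deformyl C8 ketone with the trans-fused cyclobutane | O=C1CC[C@@H]2[C@@H](c3ccccc3)c3c(OCOC)cc(OCOC)cc3O[C@@]2(C)CC[C@H]2[C@H]1CC2(C)C
A6 | alternative 3 | chroman with a C5 vinyl group and the cyclobutyl enol triflate | C=C[C@@H]1[C@@H](c2ccccc2)c2c(OCOC)cc(OCOC)cc2O[C@@]1(C)CC[C@H]1[C@H](C(=C)OS(=O)(=O)C(F)(F)F)CC1(C)C
A7 | alternative 3 | bis(methoxymethyl) ether of the deformyl target (same compound as 31) | C=C1CC[C@@H]2[C@@H](c3ccccc3)c3c(OCOC)cc(OCOC)cc3O[C@@]2(C)CC[C@H]2[C@H]1CC2(C)C
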